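**The choice.** Choosing a partner charge for a run of 10 h needs one quantity, the conversion per equivalent: the part of the starting material reacted, divided by the equivalents of partner charged, at a stated time. If that quantity holds from flask to flask, conversion follows the charge in a straight line.

| setting | birch | alder | Wednesday's | Saturday's | Thursday's |
|---|---|---|---|---|---|
| starting material | 0.20 M | 0.20 M | 0.20 M | 0.20 M | 0.20 M |
| partner | 1.7 equiv | 2.1 equiv | 1.50 equiv | 2.20 equiv | 3.40 equiv |
| transfer agent | 0.20 M | 0.20 M | 0.200 M | 0.200 M | 0.200 M |
| initiator | 1 mol% | 1 mol% | 1 mol% | 1 mol% | 1 mol% |
| remark | run made earlier | run made earlier |  |  |  |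
| time |  |  | 10 h | 10 h | 10 h |

| run | time / h | starting material / % | target / % |
|---|---|---|---|
| birch | 1.00 | 96.6 | 3.6 |
| birch | 2.00 | 94.2 | 6.2 |
| birch | 3.00 | 91.7 | 9.1 |
| birch | 4.00 | 89.4 | 10.2 |
| birch | 5.00 | 87.9 | 13.9 |
| alder | 0.417 | 99.1 | 1.2 |
| alder | 0.833 | 97.6 | 3.3 |
| alder | 1.33 | 94.6 | 4.9 |
| alder | 2.50 | 92.5 | 8.7 |
| alder | 5.00 | 84.0 | 15.7 |

(readings scatter by 0.5 percentage points)



- part of the starting material that has reacted at the end, Wednesday's
- part of the starting material that has reacted at the end, Saturday's
- part of the starting material that has reacted at the end, Thursday's
- what raising the equivalents of partner from its lowest to its highest value here does to the part of the starting material that has reacted (changes below 5 percentage points count as none) (no change / it falls / it rises)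

**First way.** At 5.00 h, averaging the loss of starting material and the gain of target, birch gives 7.65% of its partner charge and alder 7.55%. The two charges differ, yet these values agree within the scatter, so their mean 7.60% serves for both. Going from a reading to one at double its time multiplies the conversion by a mean of 1.85 in the two runs (birch's second and fourth hours, alder's last two readings). This is less than a straight line gives, and it is a reading with wide scatter. Applied to 7.60%, it gives 14.0%, the conversion per equivalent at the end of the run. Wednesday's then reaches 21.0% and Thursday's 47.7%.

**Second way.** A pseudo-first-order constant per equivalent, taken from the starting-material column alone, lets the rate sink as starting material falls. It gives 21.2% for Wednesday's, in agreement with the first way, but 41.7% for Thursday's, where they part. The alder run stops at 16.0% reacted, too little to separate them. This reckoning stays with the first way, which takes the falling-off with time as measured and assumes no cause for it.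

**The forecast.** It gives 21%, 29% and 41%, with the trend it rises, on the grounds “Treating this as pseudo-first-order over 10 h”. For Thursday's it stands 6.7 percentage points below the first way.

**The flask.** The answers are 21.2%, 31.0% and 47.7%, and the trend reads: it rises. With Wednesday's partner charge in place of its own, Thursday's stands at 21.2% instead of 47.7%, so the gap of 27 points between these flasks comes from the difference in equivalents of partner.

    initiator → 2 initiating radical (k = 0.00407 h⁻¹)
    starting material + initiating radical → capped initiator + first chain carrier (k = 1.17 × 10⁵ M⁻¹ s⁻¹)
    partner + first chain carrier → target + second chain carrier (k = 69400 M⁻¹ s⁻¹)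
    starting material + second chain carrier → by-product + first chain carrier (k = 63200 M⁻¹ s⁻¹)
    transfer agent + first chain carrier → side product + idle radical (kL = 1.21 × 10⁶ M⁻¹ h⁻¹)
    2 idle radical → ended radicals (k = 4.90 × 10⁶ M⁻¹ s⁻¹)
    2 second chain carrier → ended chains (k = 6.40 × 10⁷ M⁻¹ s⁻¹)
    partner + by-product ⇌ idle adduct, settled at all times (K = 210 M⁻¹)

**The cheat.** Divided by the charge, Wednesday's gives 14.1% and Thursday's 14.0%, against the 14.0% reckoned. Starting material stands at 79% in Wednesday's and 52% in Thursday's, yet the conversion per equivalent does not sink with it, so the second way is the one that parts from the flask. Free partner stands at 72.2% of its charge in Wednesday's and 72.1% in Thursday's. A flask like Saturday's with 0.550 equiv of partner is reckoned at 7.70%, and it stands at 7.83%.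

The data are simulated with made-up constants, noise included.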